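Percent of the starting material charged was my unit. In grey and blue, coupling partner stood above one equivalent, so starting material was the limiting reagent. In Friday's run partner was limiting.

the same everywhere: starting material 0.80 M; free catalyst 10 mol%

| flask | coupling partner | remark | time |
|---|---|---|---|
| Friday's | 0.55 equiv | run made earlier |  |
| grey | 1.10 equiv |  | 2.0 d |
| blue | 1.10 equiv |  | 4.0 d |

Friday's run (percent of the starting material charged)

| time / h | target / % |
|---|---|
| 1.00 | 0 |
| 2.00 | 9 |
| 4.00 | 13 |
| 8.00 | 21 |
| 15.0 | 31 |

(readings scatter by 1.5 percentage points)



I ran the flask slowly in my head, counting the smaller charge.

First instants: Friday's flask read 0% target at 1.00 h and 9% at 2.00 h. I read that as a short lag, with material perhaps held on the catalyst before target appeared.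

Middle: target kept rising, and its last reading, 31%, stood below that run's partner charge. So Friday's readings stopped below what its partner charge allows.

End: in grey and blue, starting material thins first. Partner then falls towards a level it cannot pass:

spare share = 1 − 1/1.10 = 9.09% of its own charge

This spare share is the part of the partner that no starting material can meet. Partner left above it measures the coupling still to come:

still to couple = 1.10 × (partner left − spare share)

Once partner stood at the spare share in grey or blue, coupling was over, and target could still change into isomer. My balance therefore keeps the isomer as an open term, since Friday's readings did not show it:

target = charge − starting material left − material on the catalyst − isomer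

So I gave no yield of my own.

- which of the two there is more of at the end, grey (target / isomer of the product)
- which of the two there is more of at the end, blue (target / isomer of the product)
- how much target is there at the end, in percent of the starting material charged: grey
- how much target is there at the end, in percent of the starting material charged: blue

The forecast gave 68% for grey and 62% for blue, with target ahead in grey and target ahead in blue. It held that “any isomerisation is slow”.

Grey ended with 51.3% target and 40.6% isomer of the product. Blue ended with 32.4% target and more isomer of the product, 65.0%.

    starting material + free catalyst ⇌ catalyst intermediate A (K = 9.30 /M, k = 2.36 /M/h)
    catalyst intermediate A → catalyst intermediate B (k = 2.22 /h)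
    coupling partner + catalyst intermediate B → catalyst intermediate C (k = 1.80 /M/h)
    catalyst intermediate C ⇌ free catalyst + target (K = 0.780 M, k = 29.9 /h)
    target + free catalyst ⇌ isomer of the product + free catalyst, rate k5*[free catalyst]*[target] forward; the back reaction follows from the equilibrium constant (K = 2.30, k = 0.653 /M/h)

Grey's target went from 56.2% at 1.00 d to 51.3% at 2.00 d, while its partner, at 13.9%, was still above the spare share, with 5.28% of the starting material still to couple; the forward half-life of target to isomer, other concentrations as charged, was 0.55 d, short against 2.0 d. Blue's partner stood close to the spare share, at 9.15% at 4.00 d, with target at 32.4%. Grey's recipe at 2.0 M of starting material stood close to it at 2.00 d, with partner at 9.24% and target at 33.9%.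

(The numbers in the tables come from a simulation for an exercise.)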